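**Retrosynthetic overview**
- The target comes from its tri-O-benzyl ether by one global hydrogenolysis. Benzyl is used rather than methyl so that the 7-OMe group survives.
- Key disconnection: the diaryl ether bond between C8 of the apigenin half and O-4' of the genkwanin half. It is made by direct C8–H aryloxylation through a transient aryl(mesityl)-λ3-iodane under copper catalysis.
- Both halves come from apigenin, one by selective 7-O-methylation and the other by exhaustive O-benzylation.
- No ring is built. Rings A, B and C of both flavone units are bought in with apigenin.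

Assumption: the target has no stereocentre and no configurationally stable axis (the diaryl ether rotates freely). It is therefore achiral, no stereocontrol is needed, and the SMILES carry no stereo descriptors.

**Step 1**
Reactants: 1 apigenin
Product: 2 genkwanin (7-O-methylapigenin)
Conditions: MeI (1.05 equiv), K2CO3 (1.1 equiv), DMF, 0 °C to rt, 12 h
Reagents that add atoms: iodomethane, CI
Why: Williamson ether synthesis under acidity control: the 7-OH, para to the ring C carbonyl, is the most acidic phenol and the only one ionised by about one equivalent of base, and the chelated 5-OH is inert, so one equivalent of MeI gives the 7-methyl ether; no stereocentre is formed.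

**Step 2**
Reactants: 1 apigenin
Product: 3 5,7,4'-tri-O-benzylapigenin
Conditions: BnBr (4.5 equiv), K2CO3 (6 equiv), n-Bu4NI (10 mol%), DMF, 80 °C, 16 h
Reagents that add atoms: benzyl bromide, BrCc1ccccc1
Why: Exhaustive Williamson etherification in which heat, excess BnBr and iodide catalysis force the hydrogen-bonded 5-OH to react, as required because a 5-O-alkyl group (not a free 5-OH) steers electrophiles to C8 and because benzyl can later be removed beside the 7-OMe group.

**Step 3**
Reactants: 3 5,7,4'-tri-O-benzylapigenin; 2 genkwanin
Product: 5 tri-O-benzyl biflavone ether (O-4' of genkwanin bonded to C8 of 5,7,4'-tri-O-benzylapigenin), via flavon-8-yl(mesityl)iodonium tosylate 4 (not isolated)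
Conditions: MesI(OAc)2 (1.1 equiv), TsOH·H2O (1.1 equiv), CH2Cl2–CF3CH2OH 4:1, rt, 3 h; concentrate; then 2 (1.2 equiv), Cu(MeCN)4BF4 (10 mol%), K2CO3 (3 equiv), DMSO, 45 °C, 12 h
Reagents that add atoms: none
Why: Proposed new method: one-pot C8–H aryloxylation of a flavone by a second flavone phenol; the Koser-type reagent made in situ attacks ring A of 3 by electrophilic aromatic substitution at C8 (para to 5-OBn and flanked only by 7-OBn and the tied-back ring oxygen, whereas C6 lies between two free OBn groups, which matches the known 8-halogenation of 5,7-dialkoxyflavones) to give the unsymmetrical λ3-iodane 4; monovalent copper then inserts into the I–C8 bond and leaves the more hindered di-ortho-methyl mesityl group on iodine as spectator; the resulting aryl trivalent copper species binds the 4'-phenoxide of 2 (its 5-OH stays chelated and unreactive) and reductively eliminates the C–O bond; because oxidative addition to trivalent iodine is easy, the electron-rich hindered C8 and the electron-poor phenol stop being a mismatched Ullmann pair, and neither aryl group has an ortho hydrogen, so no aryne pathway exists; the closest known reaction type is the copper-catalysed para-selective C–H aryloxylation and amination of simple electron-rich arenes through transient aryl(mesityl)iodonium salts, which has not been shown on a chromone or flavone C–H bond, on a position between two oxygen substituents, or for joining two polyphenol units.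

**Step 4**
Reactants: 5 tri-O-benzyl biflavone ether
Product: 6 target CNP0424791.0
Conditions: H2 (1 atm), 10% Pd/C, THF–MeOH 1:1, rt, 6 h
Reagents that add atoms: none
Why: Catalytic hydrogenolysis cleaves the three aryl benzyl ethers, while the diaryl ether, the aryl methyl ether and the conjugated chromone C2=C3 bonds are inert at 1 atm and rt; no stereocentre is formed.

**Compound list**
1 | apigenin, 5,7-dihydroxy-2-(4-hydroxyphenyl)-4H-chromen-4-one | O=c1cc(-c2ccc(O)cc2)oc2cc(O)cc(O)c12 | starting material
2 | genkwanin, 5-hydroxy-2-(4-hydroxyphenyl)-7-methoxy-4H-chromen-4-one | COc1cc(O)c2c(=O)cc(-c3ccc(O)cc3)oc2c1 | intermediate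
3 | 5,7,4'-tri-O-benzylapigenin, 5,7-bis(benzyloxy)-2-[4-(benzyloxy)phenyl]-4H-chromen-4-one | O=c1cc(-c2ccc(OCc3ccccc3)cc2)oc2cc(OCc3ccccc3)cc(OCc3ccccc3)c12 | intermediate
4 | {5,7-bis(benzyloxy)-2-[4-(benzyloxy)phenyl]-4-oxo-4H-chromen-8-yl}(2,4,6-trimethylphenyl)iodonium 4-methylbenzenesulfonate | Cc1cc(C)c([I+]c2c(OCc3ccccc3)cc(OCc3ccccc3)c3c(=O)cc(-c4ccc(OCc5ccccc5)cc4)oc23)c(C)c1.Cc1ccc(S(=O)(=O)[O-])cc1 | intermediate
5 | 2-[4-({5,7-bis(benzyloxy)-2-[4-(benzyloxy)phenyl]-4-oxo-4H-chromen-8-yl}oxy)phenyl]-5-hydroxy-7-methoxy-4H-chromen-4-one | COc1cc(O)c2c(=O)cc(-c3ccc(Oc4c(OCc5ccccc5)cc(OCc5ccccc5)c5c(=O)cc(-c6ccc(OCc7ccccc7)cc6)oc45)cc3)oc2c1 | intermediate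
6 | 2-[4-({5,7-dihydroxy-2-(4-hydroxyphenyl)-4-oxo-4H-chromen-8-yl}oxy)phenyl]-5-hydroxy-7-methoxy-4H-chromen-4-one (CNP0424791.0) | COc1cc(O)c2c(=O)cc(-c3ccc(Oc4c(O)cc(O)c5c(=O)cc(-c6ccc(O)cc6)oc45)cc3)oc2c1 | target

**Total step count:** 4. **Longest linear sequence:** 3 (1 to 3 to 5 to 6, or 1 to 2 to 5 to 6).

**Three steps most likely to fail**

Step 3 (the proposed new step). Several things could go wrong:
- The mesityl group could transfer to 2 by the uncatalysed ligand coupling.
- Some iodane could form at C6 or C3.
- The attack on ring A could be sluggish if the chromone carbonyl is protonated.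
- The 5-hydroxy-4-keto chelate of 2 could tie up the copper.

The fallback uses known chemistry, sets out from 3 and comes back at 5. Compound 3 is iodinated at C8 with NIS and catalytic CF3CO2H in MeCN at rt, giving 8-iodo-5,7,4'-tri-O-benzylapigenin F1. F1 is then joined to 2 by an Ullmann-type diaryl ether coupling (CuI 20 mol%, picolinic acid 40 mol%, K3PO4, DMSO, 90–100 °C), a ligand system suited to hindered partners.

Step 1. The risk is over-methylation at the 4'-OH, which would give mixtures that are hard to separate. The fallback replaces acidity control with a protecting-group sequence. It sets out from 1 and comes back at 2.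
- Ac2O in pyridine gives apigenin triacetate F2.
- PhSH with catalytic imidazole in NMP removes only the 7-acetate, whose phenoxide is the best leaving group, and gives 5,4'-di-O-acetylapigenin F3.
- Mitsunobu methylation of the single free phenol (MeOH, PPh3, DIAD, THF) gives 5,4'-di-O-acetylgenkwanin F4.
- Methanolysis (K2CO3, MeOH, rt) gives 2.

Step 4. The risks are poor solubility of the biflavone, catalyst poisoning by traces of iodide or copper carried over from step 3, and partial saturation of C2=C3. The fallback drops hydrogenation for Lewis-acid ether cleavage. It sets out from 5 and comes back at 6. BCl3 (6 equiv) and pentamethylbenzene (9 equiv) in CH2Cl2 from −78 to −20 °C ionise the benzyl ethers, and the benzyl cations are trapped by Friedel–Crafts alkylation of the scavenger. The 7-OMe group is untouched, because BCl3 cleaves only methyl ethers peri to the carbonyl. This fallback makes no new compound (F0).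

**Further compounds**
F1 | step 3 | 5,7-bis(benzyloxy)-2-[4-(benzyloxy)phenyl]-8-iodo-4H-chromen-4-one | O=c1cc(-c2ccc(OCc3ccccc3)cc2)oc2c(I)c(OCc3ccccc3)cc(OCc3ccccc3)c12
F2 | step 1 | apigenin triacetate | CC(=O)Oc1ccc(-c2cc(=O)c3c(OC(C)=O)cc(OC(C)=O)cc3o2)cc1
F3 | step 1 | 5,4'-di-O-acetylapigenin (7-OH free) | CC(=O)Oc1ccc(-c2cc(=O)c3c(OC(C)=O)cc(O)cc3o2)cc1
F4 | step 1 | 5,4'-di-O-acetylgenkwanin | COc1cc(OC(C)=O)c2c(=O)cc(-c3ccc(OC(C)=O)cc3)oc2c1
F0 | step 4 | none | none
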